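## Retrosynthetic overview

1. Target 32 ⇐ MOM removal, carbamoylation and CHO → CHCl2 ⇐ aldehyde diol 27 ⇐ half-reduction of the 12-membered lactone in 26, whose acyl carbon is the future CHCl2 carbon held at the acid oxidation level.
2. 26 ⇐ hydrogenation ⇐ diene 25 ⇐ double ring-closing olefin metathesis of the acyclic tetraene ester 23, which makes C3=C4 and C3′=C4′ in one operation.
3. 23 ⇐ esterification of alcohol 20 (ring A half, CH2Cl chain) with formyl acid 21 (ring B half), then crotylboration; both halves come from one diol 16 ⇐ auxiliary-controlled aryl-copper conjugate addition (sets C7) and a vinyl Grignard coupling.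
4. Enabling feature: the 22-membered [7.7]paracyclophane ring consists of two identical halves (2,6-dihydroxy-1,4-phenylene ring, carbamate carbinol C1, methyl-bearing C2, methylenes C3–C6, branch carbon C7) that differ only in the last carbon of the C7 butyl chain (CH2Cl or CHCl2). The oxygen on C1 of one half and the CHCl2 carbon of the other half flank the same C1–C7 bridge, so an ester between them makes a 12-membered lactone across C3–C4 and locks the halves head to tail.
5. Ring order: both benzene rings are bought in 1; the temporary 12-membered lactone and the 22-membered carbocycle are closed together in step 17; the lactone is opened in step 19.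

Key step: step 17

Remarks. Locants: in each half the bridge is numbered from the carbinol carbon C1 through C2 (methyl) and C3–C6 to the branching benzylic carbon C7. Unprimed locants belong to the bridge ending at the dichlorobutyl-bearing carbon, primed ones to the other bridge. Ring A carries C1 and C7′, ring B carries C7 and C1′. MOM = CH2OCH3, TBS = Si(CH3)2C(CH3)3. Assumption: the geometry of the two olefins in 24 and 25 is left undefined, since both isomers are expected and both are hydrogenated in step 18.

## Route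

Step 1
Reactants: 1 3,5-dihydroxybenzyl alcohol
Product: 2 [3,5-bis(methoxymethoxy)phenyl]methanol
Conditions: MOMCl (2.3 equiv), K2CO3, acetone, 0 °C → rt
Reagents that add atoms: chloromethyl methyl ether, COCCl
Why: Williamson O-alkylation in which K2CO3 ionises only the two phenols, so the benzylic alcohol should stay free.

Step 2
Reactants: 2 [3,5-bis(methoxymethoxy)phenyl]methanol
Product: 3 {[3,5-bis(methoxymethoxy)benzyl]oxy}(tert-butyl)dimethylsilane
Conditions: TBSCl, imidazole, DMF, rt
Reagents that add atoms: tert-butyldimethylsilyl chloride, CC(C)(C)[Si](C)(C)Cl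
Why: Standard imidazole-mediated silylation of a primary alcohol, which masks the only acidic proton before the aryl metalation.

Step 3
Reactants: 4 hex-5-en-1-ol
Product: 5 tert-butyl(hex-5-en-1-yloxy)dimethylsilane
Conditions: TBSCl, imidazole, CH2Cl2, rt
Reagents that add atoms: tert-butyldimethylsilyl chloride, CC(C)(C)[Si](C)(C)Cl
Why: Standard silylation of a primary alcohol.

Step 4
Reactants: 6 (S)-4-benzyloxazolidin-2-one, 7 acryloyl chloride
Product: 8 (S)-3-acryloyl-4-benzyloxazolidin-2-one
Conditions: Et3N, LiCl, THF, −20 °C → rt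
Reagents that add atoms: none
Why: N-acylation of the oxazolidinone under mild LiCl/Et3N conditions, which avoid strong base and polymerisation of the acryloyl unit.

Step 5
Reactants: 5 tert-butyl(hex-5-en-1-yloxy)dimethylsilane, 8 (S)-3-acryloyl-4-benzyloxazolidin-2-one
Product: 9 (S)-4-benzyl-3-[(E)-7-(tert-butyldimethylsilyloxy)hept-2-enoyl]oxazolidin-2-one
Conditions: 5 (2 equiv), second-generation Hoveyda–Grubbs catalyst RuCl2(H2IMes)(=CH-C6H4-2-O-i-Pr) (5 mol %), CH2Cl2, 40 °C
Reagents that add atoms: none
Why: Olefin cross-metathesis between a fast-reacting terminal olefin and an electron-poor acryloyl imide that does not homodimerise, which should give the E-enoyl imide.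

Step 6
Reactants: 3 {[3,5-bis(methoxymethoxy)benzyl]oxy}(tert-butyl)dimethylsilane, 9 (S)-4-benzyl-3-[(E)-7-(tert-butyldimethylsilyloxy)hept-2-enoyl]oxazolidin-2-one
Product: 12 (S)-4-benzyl-3-[(3R)-3-{2,6-bis(methoxymethoxy)-4-[(tert-butyldimethylsilyloxy)methyl]phenyl}-7-(tert-butyldimethylsilyloxy)heptanoyl]oxazolidin-2-one, via aryllithium 10 (not isolated), via arylmagnesium bromide 11 (not isolated)
Conditions: 3 (2 equiv), n-BuLi, THF, 0 °C; MgBr2·OEt2, −20 °C; CuBr·SMe2 (1 equiv), THF/Me2S, −40 °C; then 9, −40 → −10 °C; aq. NH4Cl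
Reagents that add atoms: none
Why: Directed ortho-lithiation between the two MOM ethers followed by auxiliary-controlled copper-mediated conjugate addition, in which the aryl group attacks the β-carbon of the magnesium-chelated s-cis enoyl imide on the face opposite the benzyl group and so sets the future C7 as (3R).

Step 7
Reactants: 12 the conjugate adduct
Product: 13 (3R)-3-{2,6-bis(methoxymethoxy)-4-[(tert-butyldimethylsilyloxy)methyl]phenyl}-7-(tert-butyldimethylsilyloxy)heptan-1-ol
Conditions: LiBH4, MeOH (1 equiv), THF, 0 °C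
Reagents that add atoms: none
Why: Reductive cleavage of the N-acyl oxazolidinone by hydride attack at the exocyclic carbonyl, which releases the auxiliary and leaves the stereocentre untouched.

Step 8
Reactants: 13 the primary alcohol
Product: 14 tert-butyl{[(5R)-5-{2,6-bis(methoxymethoxy)-4-[(tert-butyldimethylsilyloxy)methyl]phenyl}-7-iodoheptyl]oxy}dimethylsilane
Conditions: I2, PPh3, imidazole, CH2Cl2, 0 °C → rt
Reagents that add atoms: iodine, II
Why: Appel-type iodination through an alkoxyphosphonium ion, which is compatible with silyl and MOM ethers.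

Step 9
Reactants: 14 the primary iodide
Product: 15 tert-butyl{[(5R)-5-{2,6-bis(methoxymethoxy)-4-[(tert-butyldimethylsilyloxy)methyl]phenyl}non-8-en-1-yl]oxy}dimethylsilane
Conditions: CH2=CHMgBr (3 equiv), CuI (20 mol %), THF, −30 → 0 °C
Reagents that add atoms: vinylmagnesium bromide, C=C[Mg]Br
Why: Copper-catalysed Grignard cross-coupling at an unhindered primary sp3 carbon, which installs the but-3-enyl arm (C6, C5, C4 and the methylidene lost later) without touching C7.

Step 10
Reactants: 15 the bis-silyl ether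
Product: 16 (5R)-5-[4-(hydroxymethyl)-2,6-bis(methoxymethoxy)phenyl]non-8-en-1-ol
Conditions: n-Bu4NF (2.5 equiv), THF, rt
Reagents that add atoms: none
Why: Fluoride desilylation of both primary silyl ethers, which leaves the aryl MOM ethers intact and gives the diol common to both halves.

Step 11
Reactants: 16 the diol
Product: 17 4-[(5R)-9-hydroxynon-1-en-5-yl]-3,5-bis(methoxymethoxy)benzaldehyde
Conditions: activated MnO2, CH2Cl2, rt
Reagents that add atoms: none
Why: MnO2 oxidises benzylic alcohols chemoselectively, so the aliphatic primary alcohol should remain.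

Step 12
Reactants: 17 the hydroxy aldehyde
Product: 18 4-[(5R)-9-chloronon-1-en-5-yl]-3,5-bis(methoxymethoxy)benzaldehyde
Conditions: N-chlorosuccinimide, PPh3, CH2Cl2, 0 °C → rt
Reagents that add atoms: N-chlorosuccinimide, ClN1C(=O)CCC1=O
Why: Appel-type chlorination with a chlorophosphonium salt that, unlike PPh3/CCl4, generates no dichloromethylene ylide and therefore spares the aldehyde.

Step 13
Reactants: 18 the chloro aldehyde, 19 (Z)-crotylboronic acid pinacol ester
Product: 20 (1R,2S)-1-{4-[(5R)-9-chloronon-1-en-5-yl]-3,5-bis(methoxymethoxy)phenyl}-2-methylbut-3-en-1-ol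
Conditions: (R)-TRIP (3,3′-bis(2,4,6-triisopropylphenyl)-1,1′-binaphthyl-2,2′-diyl hydrogen phosphate, 5 mol %), toluene, 4 Å MS, −30 °C; aq. work-up
Reagents that add atoms: none
Why: Chiral phosphoric acid-catalysed crotylboration through a closed chair (Zimmerman–Traxler) transition state, in which the Z-boronate fixes the syn relationship and the (R)-catalyst directs attack to the Re face of the aryl aldehyde, giving C1 (R) and C2 (S).

Step 14
Reactants: 16 the diol
Product: 21 (5R)-5-[4-formyl-2,6-bis(methoxymethoxy)phenyl]non-8-enoic acid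
Conditions: TEMPO (20 mol %), PhI(OAc)2 (3.3 equiv), MeCN/H2O, rt
Reagents that add atoms: water, O
Why: Oxoammonium oxidation in wet acetonitrile takes the aliphatic primary alcohol through its aldehyde hydrate to the acid, while the benzylic alcohol should stop at the poorly hydrated aryl aldehyde.

Step 15
Reactants: 20 the ring A alcohol, 21 the ring B formyl acid
Product: 22 (1R,2S)-1-{4-[(5R)-9-chloronon-1-en-5-yl]-3,5-bis(methoxymethoxy)phenyl}-2-methylbut-3-en-1-yl (5R)-5-[4-formyl-2,6-bis(methoxymethoxy)phenyl]non-8-enoate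
Conditions: EDC·HCl, DMAP, CH2Cl2, 0 °C → rt
Reagents that add atoms: none
Why: Steglich esterification joins the C1 oxygen of the ring A half to the side-chain carboxyl of the ring B half without affecting the aldehyde or any stereocentre.

Step 16
Reactants: 22 the ester aldehyde, 19 (Z)-crotylboronic acid pinacol ester
Product: 23 (1R,2S)-1-{4-[(5R)-9-chloronon-1-en-5-yl]-3,5-bis(methoxymethoxy)phenyl}-2-methylbut-3-en-1-yl (5R)-5-{4-[(1R,2S)-1-hydroxy-2-methylbut-3-en-1-yl]-2,6-bis(methoxymethoxy)phenyl}non-8-enoate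
Conditions: (R)-TRIP (5 mol %), toluene, 4 Å MS, −30 °C; aq. work-up
Reagents that add atoms: none
Why: The same catalyst-controlled syn-crotylboration as in step 13 sets C1′ (R) and C2′ (S), with the remote stereocentres, the ester and the alkyl chloride as spectators.

Step 17
Reactants: 23 the tetraene hydroxy ester
Product: 25 lactone-bridged [7.7]paracyclophane diene (C3=C4 and C3′=C4′; C1–O joined to C7 by a C(=O)(CH2)3 strap; OH on C1′; 4-chlorobutyl on C7′; four OMOM), via lactone triene 24 (not isolated)
Conditions: second-generation Grubbs catalyst RuCl2(H2IMes)(PCy3)(=CHPh) (2 × 10 mol %), CH2Cl2 (1 mM), 40 °C, slow argon stream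
Reagents that add atoms: none
Why: A ruthenium alkylidene loads onto one of the unhindered butenyl termini and two ring-closing olefin metatheses follow by [2+2] cycloaddition and cycloreversion, each releasing ethene, so that C3=C4 and C3′=C4′ are made in one flask; the closest known reaction types are ring-closing metathesis of ω-alkenyl esters to 12-membered lactones and the head-to-tail metathesis cyclodimerisation of resorcinol ethers bearing a 2-methylbut-3-enyl arm and a but-3-enyl arm to [7.7]paracyclophane dienes. The 12-membered lactone is closed by joining the vinyl carbon on C2 (C3) to the butenyl terminus on C7 (C4), the ester holding these two olefins on one chain, and the 22-membered carbocycle is closed by the same kind of union between the vinyl group on C2′ and the butenyl terminus on C7′. No stereocentre is created and none is touched, since C2 and C2′ are allylic but carry no acidic or ionisable substituent, and the olefin geometry is irrelevant because both double bonds are hydrogenated in step 18. The step needs head-to-tail pairing and ring closure instead of chain growth. Closure within one half is excluded because the two arms on each benzene ring are para to each other, the ester strap puts one head olefin and one tail olefin of the two halves inside a 12-membered ring and leaves a single partner for each remaining olefin once that ring exists, and the mis-paired tail-to-tail product is an unhindered 1,2-disubstituted olefin that the catalyst re-opens, so the system can funnel to the doubly closed head-to-tail product. High dilution and removal of ethene should secure cyclisation over oligomerisation.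

Step 18
Reactants: 25 the bicyclic diene
Product: 26 lactone-bridged [7.7]paracyclophane (both bridges saturated)
Conditions: H2 (4 atm), RhCl(PPh3)3 (10 mol %), benzene/EtOH, 40 °C
Reagents that add atoms: none
Why: Homogeneous hydrogenation of the two 1,2-disubstituted olefins, chosen because it should not hydrogenolyse the benzylic C–O bonds or the C–Cl bond.

Step 19
Reactants: 26 the saturated lactone
Product: 27 aldehyde diol (OH on C1 and C1′; 4-oxobutyl on C7; 4-chlorobutyl on C7′; four OMOM)
Conditions: i-Bu2AlH (3 equiv), CH2Cl2, −78 °C; MeOH, then aq. Rochelle salt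
Reagents that add atoms: none
Why: Half-reduction of the ester, whose tetrahedral aluminium hemiacetal persists at −78 °C and collapses on work-up, releases the C1 hydroxyl and delivers the acyl carbon as the aldehyde needed for the CHCl2 group.

Step 20
Reactants: 27 the aldehyde diol
Product: 29 gem-dichloride diol (4,4-dichlorobutyl on C7), via hydrazone 28 (not isolated)
Conditions: N2H4·H2O, EtOH, 4 Å MS, 0 °C → rt; evaporate; then CuCl2 (6 equiv), Et3N (3 equiv), MeOH, 0 °C → rt
Reagents that add atoms: copper dichloride, Cl[Cu]Cl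
Why: Oxidation of the aldehyde hydrazone by CuCl2 to the diazoalkane, followed by two chlorine transfers from copper with loss of N2, converts CH=O into CHCl2 under conditions that tolerate free alcohols, MOM ethers and the alkyl chloride.

Step 21
Reactants: 29 the gem-dichloride diol
Product: 31 bis-carbamate tetrakis(MOM) ether, via bis(trichloroacetylcarbamate) 30 (not isolated)
Conditions: Cl3CC(O)NCO (2.5 equiv), CH2Cl2, 0 °C; then K2CO3 (cat.), MeOH, rt
Reagents that add atoms: trichloroacetyl isocyanate, O=C=NC(=O)C(Cl)(Cl)Cl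
Why: Addition of the two secondary alcohols to the highly electrophilic isocyanate and mild methanolysis of the trichloroacetyl groups gives the primary carbamates with retention at C1 and C1′.

Step 22
Reactants: 31 the bis-carbamate tetrakis(MOM) ether
Product: 32 CNP0310589.1
Conditions: HCl (1.25 M in MeOH), THF, 0 °C → rt
Reagents that add atoms: none
Why: Acid-catalysed transacetalisation removes the four aryl MOM ethers, while the benzylic carbamates should survive because the ring oxygens are meta to C1 and C1′ and do not stabilise a benzylic cation.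

## Compound list

1 | 3,5-dihydroxybenzyl alcohol | OCc1cc(O)cc(O)c1 | starting material
2 | [3,5-bis(methoxymethoxy)phenyl]methanol | OCc1cc(OCOC)cc(OCOC)c1 | intermediate
3 | {[3,5-bis(methoxymethoxy)benzyl]oxy}(tert-butyl)dimethylsilane | CC(C)(C)[Si](C)(C)OCc1cc(OCOC)cc(OCOC)c1 | intermediate
4 | hex-5-en-1-ol | OCCCCC=C | starting material
5 | tert-butyl(hex-5-en-1-yloxy)dimethylsilane | C=CCCCCO[Si](C)(C)C(C)(C)C | intermediate
6 | (S)-4-benzyloxazolidin-2-one | O=C1N[C@@H](Cc2ccccc2)CO1 | starting material
7 | acryloyl chloride | C=CC(Cl)=O | starting material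
8 | (S)-3-acryloyl-4-benzyloxazolidin-2-one | C=CC(=O)N1C(=O)OC[C@@H]1Cc1ccccc1 | intermediate
9 | (S)-4-benzyl-3-[(E)-7-(tert-butyldimethylsilyloxy)hept-2-enoyl]oxazolidin-2-one | CC(C)(C)[Si](C)(C)OCCCC/C=C/C(=O)N1C(=O)OC[C@@H]1Cc1ccccc1 | intermediate
10 | {2,6-bis(methoxymethoxy)-4-[(tert-butyldimethylsilyloxy)methyl]phenyl}lithium (formed in the flask) | [Li]c1c(OCOC)cc(CO[Si](C)(C)C(C)(C)C)cc1OCOC | intermediate
11 | {2,6-bis(methoxymethoxy)-4-[(tert-butyldimethylsilyloxy)methyl]phenyl}magnesium bromide (formed in the flask) | Br[Mg]c1c(OCOC)cc(CO[Si](C)(C)C(C)(C)C)cc1OCOC | intermediate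
12 | (S)-4-benzyl-3-[(3R)-3-{2,6-bis(methoxymethoxy)-4-[(tert-butyldimethylsilyloxy)methyl]phenyl}-7-(tert-butyldimethylsilyloxy)heptanoyl]oxazolidin-2-one | O=C(C[C@@H](CCCCO[Si](C)(C)C(C)(C)C)c1c(OCOC)cc(CO[Si](C)(C)C(C)(C)C)cc1OCOC)N1C(=O)OC[C@@H]1Cc1ccccc1 | intermediate
13 | (3R)-3-{2,6-bis(methoxymethoxy)-4-[(tert-butyldimethylsilyloxy)methyl]phenyl}-7-(tert-butyldimethylsilyloxy)heptan-1-ol | OCC[C@@H](CCCCO[Si](C)(C)C(C)(C)C)c1c(OCOC)cc(CO[Si](C)(C)C(C)(C)C)cc1OCOC | intermediate
14 | tert-butyl{[(5R)-5-{2,6-bis(methoxymethoxy)-4-[(tert-butyldimethylsilyloxy)methyl]phenyl}-7-iodoheptyl]oxy}dimethylsilane | ICC[C@@H](CCCCO[Si](C)(C)C(C)(C)C)c1c(OCOC)cc(CO[Si](C)(C)C(C)(C)C)cc1OCOC | intermediate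
15 | tert-butyl{[(5R)-5-{2,6-bis(methoxymethoxy)-4-[(tert-butyldimethylsilyloxy)methyl]phenyl}non-8-en-1-yl]oxy}dimethylsilane | C=CCC[C@@H](CCCCO[Si](C)(C)C(C)(C)C)c1c(OCOC)cc(CO[Si](C)(C)C(C)(C)C)cc1OCOC | intermediate
16 | (5R)-5-[4-(hydroxymethyl)-2,6-bis(methoxymethoxy)phenyl]non-8-en-1-ol | C=CCC[C@@H](CCCCO)c1c(OCOC)cc(CO)cc1OCOC | intermediate
17 | 4-[(5R)-9-hydroxynon-1-en-5-yl]-3,5-bis(methoxymethoxy)benzaldehyde | C=CCC[C@@H](CCCCO)c1c(OCOC)cc(C=O)cc1OCOC | intermediate
18 | 4-[(5R)-9-chloronon-1-en-5-yl]-3,5-bis(methoxymethoxy)benzaldehyde | C=CCC[C@@H](CCCCCl)c1c(OCOC)cc(C=O)cc1OCOC | intermediate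
19 | (Z)-crotylboronic acid pinacol ester, 2-[(2Z)-but-2-en-1-yl]-4,4,5,5-tetramethyl-1,3,2-dioxaborolane | C/C=C\CB1OC(C)(C)C(C)(C)O1 | starting material
20 | (1R,2S)-1-{4-[(5R)-9-chloronon-1-en-5-yl]-3,5-bis(methoxymethoxy)phenyl}-2-methylbut-3-en-1-ol (ring A half) | C=CCC[C@@H](CCCCCl)c1c(OCOC)cc(cc1OCOC)[C@H](O)[C@@H](C)C=C | intermediate
21 | (5R)-5-[4-formyl-2,6-bis(methoxymethoxy)phenyl]non-8-enoic acid (ring B half) | C=CCC[C@@H](CCCC(O)=O)c1c(OCOC)cc(C=O)cc1OCOC | intermediate
22 | (1R,2S)-1-{4-[(5R)-9-chloronon-1-en-5-yl]-3,5-bis(methoxymethoxy)phenyl}-2-methylbut-3-en-1-yl (5R)-5-[4-formyl-2,6-bis(methoxymethoxy)phenyl]non-8-enoate | C=CCC[C@@H](CCCCCl)c1c(OCOC)cc(cc1OCOC)[C@H](OC(=O)CCC[C@H](CCC=C)c1c(OCOC)cc(C=O)cc1OCOC)[C@@H](C)C=C | intermediate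
23 | (1R,2S)-1-{4-[(5R)-9-chloronon-1-en-5-yl]-3,5-bis(methoxymethoxy)phenyl}-2-methylbut-3-en-1-yl (5R)-5-{4-[(1R,2S)-1-hydroxy-2-methylbut-3-en-1-yl]-2,6-bis(methoxymethoxy)phenyl}non-8-enoate | C=CCC[C@@H](CCCCCl)c1c(OCOC)cc(cc1OCOC)[C@H](OC(=O)CCC[C@H](CCC=C)c1c(OCOC)cc(cc1OCOC)[C@H](O)[C@@H](C)C=C)[C@@H](C)C=C | intermediate
24 | lactone triene: 12-membered lactone (C3=C4 closed) still carrying the but-3-enyl arm on C7′ and the 2-methylbut-3-enyl carbinol on ring B (formed in the flask) | C=CCC[C@@H](CCCCCl)c1c(OCOC)cc(cc1OCOC)[C@@H]2OC(=O)CCC[C@H](CCC=C[C@@H]2C)c3c(OCOC)cc(cc3OCOC)[C@H](O)[C@@H](C)C=C | intermediate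
25 | lactone-bridged [7.7]paracyclophane diene (C3=C4, C3′=C4′; stereocentres as in the target) | C1=CCC[C@@H](CCCCCl)c2c(OCOC)cc(cc2OCOC)[C@H](OC(=O)CCC3)[C@@H](C)C=CCC[C@@H]3c4c(OCOC)cc(cc4OCOC)[C@H](O)[C@H]1C | intermediate
26 | lactone-bridged [7.7]paracyclophane with saturated bridges | C1CCC[C@@H](CCCCCl)c2c(OCOC)cc(cc2OCOC)[C@H](OC(=O)CCC3)[C@@H](C)CCCC[C@@H]3c4c(OCOC)cc(cc4OCOC)[C@H](O)[C@H]1C | intermediate
27 | aldehyde diol: tetrakis(MOM) [7.7]paracyclophane-1,1′-diol with 4-oxobutyl on C7 and 4-chlorobutyl on C7′ | C1CCC[C@@H](CCCCCl)c2c(OCOC)cc(cc2OCOC)[C@H](O)[C@@H](C)CCCC[C@@H](CCCC=O)c4c(OCOC)cc(cc4OCOC)[C@H](O)[C@H]1C | intermediate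
28 | hydrazone of 27 (formed in the flask) | C1CCC[C@@H](CCCCCl)c2c(OCOC)cc(cc2OCOC)[C@H](O)[C@@H](C)CCCC[C@@H](CCCC=NN)c4c(OCOC)cc(cc4OCOC)[C@H](O)[C@H]1C | intermediate
29 | gem-dichloride diol: 4,4-dichlorobutyl on C7, 4-chlorobutyl on C7′ | C1CCC[C@@H](CCCCCl)c2c(OCOC)cc(cc2OCOC)[C@H](O)[C@@H](C)CCCC[C@@H](CCCC(Cl)Cl)c4c(OCOC)cc(cc4OCOC)[C@H](O)[C@H]1C | intermediate
30 | bis(N-trichloroacetylcarbamate) of 29 (formed in the flask) | C1CCC[C@@H](CCCCCl)c2c(OCOC)cc(cc2OCOC)[C@H](OC(=O)NC(=O)C(Cl)(Cl)Cl)[C@@H](C)CCCC[C@@H](CCCC(Cl)Cl)c4c(OCOC)cc(cc4OCOC)[C@H](OC(=O)NC(=O)C(Cl)(Cl)Cl)[C@H]1C | intermediate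
31 | bis-carbamate tetrakis(MOM) ether of the target | C1CCC[C@@H](CCCCCl)c2c(OCOC)cc(cc2OCOC)[C@H](OC(N)=O)[C@@H](C)CCCC[C@@H](CCCC(Cl)Cl)c4c(OCOC)cc(cc4OCOC)[C@H](OC(N)=O)[C@H]1C | intermediate
32 | CNP0310589.1 | C[C@H]1CCCC[C@@H](CCCCCl)c2c(O)cc(cc2O)[C@H](OC(N)=O)[C@@H](C)CCCC[C@@H](CCCC(Cl)Cl)c2c(O)cc(cc2O)[C@@H]1OC(N)=O | target

## Step count and risks

Total step count: 22. Longest linear sequence: 18 steps (1 → 32 through steps 1, 2, 6–13 and 15–22).

**Step 17 (double ring-closing metathesis).** The cascade may stall at mis-paired head-to-head or tail-to-tail closures, or drift into intermolecular chain growth, instead of funnelling to the doubly closed product. The fallback separates the two ring closures and sets out from 22, which carries only one head olefin. Ring-closing metathesis of 22 (second-generation Grubbs catalyst, CH2Cl2, 1 mM, 40 °C) should give the 12-membered lactone aldehyde F1, with the C3=C4 bond in place and only a reversible tail-to-tail closure as competitor. Crotylboration of F1 with 19 under the conditions of step 16 then gives lactone triene 24 as an isolated compound. A second ring-closing metathesis of 24, which has a single possible olefin pair, closes the 22-membered ring and returns to the route at 25.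

**Step 6 (aryl-copper conjugate addition).** The aryl nucleophile flanked by two MOM ethers may add sluggishly or with eroded facial selectivity. The fallback inverts the roles so that the arene sits in the acceptor; it sets out from 3. Lithiation of 3 and quenching with DMF gives the benzaldehyde F2. Horner–Wadsworth–Emmons olefination of F2 with (R)-4-benzyl-3-[(diethoxyphosphoryl)acetyl]oxazolidin-2-one (LiCl, i-Pr2NEt, MeCN) gives the E-cinnamoyl imide F3. Copper-mediated addition of 4-(tert-butyldimethylsilyloxy)butylmagnesium bromide (CuBr·SMe2, THF/Me2S, −40 °C) gives the adduct F4. F4 has the same configuration at the new centre as 12, because both the auxiliary enantiomer and the roles of nucleophile and β-substituent are exchanged. LiBH4 reduction of F4 as in step 7 returns to the route at 13.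

**Step 20 (aldehyde to gem-dichloride).** Azine formation at the hydrazone stage, or capture of the diazo and copper-carbenoid intermediates by solvent or by the free hydroxyls, may divert material. The fallback uses deoxygenative dichlorination by a chlorophosphonium reagent on a substrate with masked hydroxyls; it sets out from 27. Acetylation (Ac2O, pyridine, DMAP) gives the diacetate aldehyde F5. Treatment of F5 with (PhO)3P/Cl2 (CH2Cl2, −78 °C → rt) converts CH=O into CHCl2 and gives the diacetate gem-dichloride F6. Methanolysis of F6 (K2CO3, MeOH) removes the acetates and returns to the route at 29.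

Further compounds
F1 | step 17 | 12-membered lactone aldehyde (C3=C4 closed; but-3-enyl arm on C7′; formyl group on ring B) | C=CCC[C@@H](CCCCCl)c1c(OCOC)cc(cc1OCOC)[C@@H]2OC(=O)CCC[C@H](CCC=C[C@@H]2C)c3c(OCOC)cc(C=O)cc3OCOC
F2 | step 6 | 2,6-bis(methoxymethoxy)-4-[(tert-butyldimethylsilyloxy)methyl]benzaldehyde | O=Cc1c(OCOC)cc(CO[Si](C)(C)C(C)(C)C)cc1OCOC
F3 | step 6 | (R)-4-benzyl-3-[(E)-3-{2,6-bis(methoxymethoxy)-4-[(tert-butyldimethylsilyloxy)methyl]phenyl}acryloyl]oxazolidin-2-one | O=C(/C=C/c1c(OCOC)cc(CO[Si](C)(C)C(C)(C)C)cc1OCOC)N1C(=O)OC[C@H]1Cc1ccccc1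
F4 | step 6 | (R)-4-benzyl-3-[(3R)-3-{2,6-bis(methoxymethoxy)-4-[(tert-butyldimethylsilyloxy)methyl]phenyl}-7-(tert-butyldimethylsilyloxy)heptanoyl]oxazolidin-2-one | O=C(C[C@@H](CCCCO[Si](C)(C)C(C)(C)C)c1c(OCOC)cc(CO[Si](C)(C)C(C)(C)C)cc1OCOC)N1C(=O)OC[C@H]1Cc1ccccc1
F5 | step 20 | diacetate of aldehyde diol 27 | C1CCC[C@@H](CCCCCl)c2c(OCOC)cc(cc2OCOC)[C@H](OC(C)=O)[C@@H](C)CCCC[C@@H](CCCC=O)c4c(OCOC)cc(cc4OCOC)[C@H](OC(C)=O)[C@H]1C
F6 | step 20 | diacetate of gem-dichloride diol 29 | C1CCC[C@@H](CCCCCl)c2c(OCOC)cc(cc2OCOC)[C@H](OC(C)=O)[C@@H](C)CCCC[C@@H](CCCC(Cl)Cl)c4c(OCOC)cc(cc4OCOC)[C@H](OC(C)=O)[C@H]1C
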